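Atom locants used throughout: ring A is C1(Me)=C2–C3(OH)–C4(Br)–C5(Me2)–C6, ring B is C6–C7–C8–C9(Me)=C10(Br)–C11. Compound numbers are those of the steps and the compound list below.

## Analysis of the target

Compound 17 is a spiro[5.5]undecadiene of the chamigrene type. Ring A is the cyclohexene C1(Me)=C2–C3(OH)–C4(Br)–C5(Me2)–C6 and ring B the cyclohexene C6–C7–C8–C9(Me)=C10(Br)–C11, joined at the quaternary spiro carbon C6. There are three stereocentres, C3, C4 and C6, all S. On ring A the C3 hydroxyl and the C4 bromine are trans; the hydroxyl lies on the face that carries C7 and the bromine on the face that carries C11. C6 is stereogenic only because the two arms of ring B differ, and it is wedged between the quaternary C5 and the substituted alkene carbon C1, so it is hard to build and hard to use as a control element unless something is tethered to it. The sensitive groups are the trans-bromohydrin (epoxide closure in base), the allylic alcohol (ionisation in acid), the secondary neopentyl-type bromide at C4 and the tetrasubstituted vinyl bromide, whose bromine must sit on C10 and not on C9. The hard part is C4: an unactivated position next to C5 that must receive bromine with defined configuration relative to the remote C6. The strategy rests on one feature: C3 and C6 are 1,4 across ring A and the C3 oxygen is cis to C7, so a carboxyl group at C7 can reach C3 as a bridging lactone oxygen while electrophilic bromine enters C4 from the other face.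

## Retrosynthetic reasoning

17 from 16. The last disconnection is only the C3–O silyl ether. The free trans-bromohydrin closes to an epoxide under base, so the oxygen stays masked through every basic step and is released under acidic fluoride at the end.

16 from 14. Ring B is cut at C8–C9. This bond joins an sp3 carbon to the C9 end of the dibromoalkene, so it can be made by intramolecular B-alkyl Suzuki–Miyaura coupling of borane 15, formed by hydroboration of the vinyl group of 14. Cutting here keeps the C10 bromine untouched as the second halogen of the arm. A cut at C9=C10 would call for metathesis of a vinyl bromide to a tetrasubstituted alkene, and a cut at C7–C8 would need substitution at a neopentyl carbon.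

14 from 10. C8 is added as a methylene unit to a C7 aldehyde (13), and C7 is the former lactone carbonyl of 10. The lactone is opened by hydride reduction to diol 11, both hydroxyls are silylated (12), and the primary silyl ether alone is oxidised to the aldehyde. The tether carbon therefore becomes C7 of ring B and is not discarded.

10 from 8 and 9. This is the key disconnection: the C3–O and C4–Br bonds are removed together. In the forward sense the brominating agent 9 attacks C4 of the C1=C2–C3=C4 diene of acid 8 and the C7 carboxylate closes onto C3. The temporary 2-oxabicyclo[2.2.2]octenone ring forces oxygen onto the C7 face and bromine onto the opposite face, so both new stereocentres are derived from C6. No skeletal bond is formed.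

8 from 6. The single enantiomer is obtained by resolution of racemic acid 6 through its salt 7 with a chiral amine. The carboxylic acid is the only handle for salt formation in the route, and resolving before the key step means that everything after it is carried as one enantiomer.

6 from 4 and 2. The C6–C11 bond is cut. Alkylation of the trienediolate 5 of acid 4 at its α-carbon with the allylic bromide 2 creates the quaternary centre and moves the diene into the C1=C2–C3=C4 position that the key step needs. The acid dianion is used instead of an ester enolate because an ester at the finished quaternary centre, flanked by C5 and C1, would resist hydrolysis, and the forcing base required would endanger the dibromoalkene.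

4 from 3, and 2 from 1. The hindered ester 3 is saponified before the sensitive arm is present. The electrophile 2 comes from anti dibromination of alkyne 1, which sets the E geometry that places the C9 bromine cis to C11, as the ring closure requires, and supplies the C10 bromine of the target from the first step.

## Alternatives that were turned down

Alternative 1: The disconnection is the C6–C7 bond of ring B together with the C9=C10 alkene, traced back to a cation cascade. Acid would ionise a tertiary cyclopropylcarbinol at C9; the C6–C10 cyclopropane bond opens to the vinyl bromide and a C6 cation, C7 shifts from C1 to C6 and closes ring B, and loss of a proton from C2 gives A1, (6R)-8-bromo-1,5,5,9-tetramethylspiro[5.5]undeca-1,8-diene.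
- For: one step makes ring B, the quaternary centre and the vinyl bromide, with the bromine position fixed by the bromocyclopropane, and C6 is set by a stereospecific 1,2-shift. In bond-forming economy this is stronger than the chosen route, which needs a separate alkylation and a separate coupling.
- Against: A1 carries neither the C3 oxygen nor the C4 bromine. C3 is allylic and could be oxidised, but C4 is an isolated methylene next to C5, so the bromohydrin would have to come from a C3 ketone by α-bromination and reduction, with both centres set by weak substrate control from the remote C6. The C6 cation is also flanked by the C5 gem-dimethyl group, so a methyl shift competes with the C7 shift, and the fused tricyclic substrate with several stereocentres needs a long synthesis of its own.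
- Comparison: the chosen strategy spends more steps on ring B, but C3 and C4 are set by a tethered, stereospecific addition.

Alternative 2: The disconnection is the C1–C6 bond of ring A. A Z enol triflate at C1 would undergo oxidative addition to zerovalent palladium with a chiral ligand, 6-exo insertion across the C6=C7 alkene of a Birch-type 1,4-cyclohexadiene and β-hydride elimination toward C8, giving A2, (6S)-10-methoxy-1,5,5,9-tetramethylspiro[5.5]undeca-1,7,9-trien-3-one.
- For: C6 is formed catalytically and enantioselectively. This is stronger than the resolution used here, which discards half of the material. C3 is already oxygenated.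
- Against: the insertion must create a quaternary carbon next to the quaternary C5. In ring A the C3 ketone must then be turned into the trans-bromohydrin by bromination at C4 and carbonyl reduction, each under substrate control from the spiro centre. In ring B the methoxydiene must become the C9=C10 vinyl bromide with C7–C8 saturated, which means enol ether hydrolysis, a regiochemically delicate ketone-to-vinyl-bromide conversion and a selective alkene reduction, all beside a second enone.
- Comparison: the chosen strategy gives up catalytic asymmetry, but it derives C3 and C4 directly from C6 and carries the C10 bromine from the first step.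

Alternative 3: The disconnection is the C6–C11 bond, followed by insertion of C10. A C9 methyl ketone of the ionone family would be converted by a lithiated silyl diazomethane into an alkylidene carbene C9=C11, which inserts into the tertiary allylic C6–H bond with retention and closes a spirocyclopentene, giving A3, tert-butyldimethyl{[(5R,8R)-2,6,10,10-tetramethylspiro[4.5]deca-1,6-dien-8-yl]oxy}silane.
- For: C6 is made stereospecifically from a C–H stereocentre of a cheap monocyclic precursor, and the C3 oxygen is already in place with a known relation to it. On the setting of C6 this is as strong as or stronger than the chosen route.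
- Against: the one-carbon ring expansion must place a bromine-bearing C10 between C9 and C11. A dihalocarbene cannot reliably distinguish the two trisubstituted alkenes C9=C11 and C1=C2. Opening of the dihalocyclopropane gives a 2-bromoallyl cation whose capture at C9 or C11 is regiochemically open and leaves an extra allylic group or a diene to remove. C4 still has no bromine and is an unactivated methylene.
- Comparison: the chosen strategy introduces the C4 bromine together with the C3 oxygen in one operation and needs no ring expansion.

Key step: step 6

Assumption: 1-phenylethylamine is used as the enantiomer whose less soluble salt with racemic acid 6 contains the (R)-acid, and the assignment is secured by X-ray analysis of salt 7 or lactone 10.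

## Route

Step 1
Reactants: 1 1-bromobut-2-yne
Product: 2 (E)-1,2,3-tribromobut-2-ene
Conditions: Br2 (1.0 equiv), CH2Cl2, −30 → 0 °C, dark; distillation
Reagents that add atoms: bromine, BrBr
Why: Electrophilic anti addition of bromine to the alkyne through a bridged bromonium ion should give the E dibromide, and the deactivated product does not add a second equivalent. The E geometry places the C9 bromine cis to C11, as the later ring closure needs.

Step 2
Reactants: 3 ethyl safranate (ethyl 2,6,6-trimethylcyclohexa-1,3-diene-1-carboxylate)
Product: 4 safranic acid (2,6,6-trimethylcyclohexa-1,3-diene-1-carboxylic acid)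
Conditions: KOH, ethylene glycol–H2O, 120 °C; then 2 M HCl
Reagents that add atoms: potassium hydroxide, [K+].[OH-]
Why: Saponification of a hindered ester under forcing conditions, done here because no sensitive group is present yet. Any 2,4-diene isomer of 4 formed by base-induced double-bond migration leads to the same dianion in step 3.

Step 3
Reactants: 4 safranic acid; 2 (E)-1,2,3-tribromobut-2-ene
Product: 6 racemic 1-[(2E)-2,3-dibromobut-2-en-1-yl]-2,6,6-trimethylcyclohexa-2,4-diene-1-carboxylic acid, via dilithium trienediolate 5 (not isolated)
Conditions: LDA (2.3 equiv), THF, −78 → 25 °C; DMPU, then 2, −78 → 0 °C; 1 M HCl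
Reagents that add atoms: none
Why: Alkylation of a carboxylic acid dianion: the second equivalent of LDA removes a C4 proton of the lithium carboxylate, and the linear trienediolate 5 should react with the allylic bromide at its α-carbon C6 by SN2 displacement, creating the quaternary centre and leaving the diene at C1=C2–C3=C4. Warming before the electrophile is added allows a cross-conjugated dianion from deprotonation of the C1 methyl to equilibrate to 5; the vinylic bromines of 2 are inert to substitution.

Step 4
Reactants: 6 racemic acid
Product: 7 1-phenylethylammonium (1R)-1-[(2E)-2,3-dibromobut-2-en-1-yl]-2,6,6-trimethylcyclohexa-2,4-diene-1-carboxylate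
Conditions: 1-phenylethylamine (1.0 equiv; the enantiomer that gives the drawn configuration at C6), acetone, recrystallisation to constant rotation
Reagents that add atoms: 1-phenylethylamine, CC(N)c1ccccc1
Why: Classical resolution through diastereomeric ammonium carboxylates. No stereocentre is formed; the (R)-configured C6 is selected by crystallisation.

Step 5
Reactants: 7 ammonium carboxylate salt
Product: 8 (1R)-1-[(2E)-2,3-dibromobut-2-en-1-yl]-2,6,6-trimethylcyclohexa-2,4-diene-1-carboxylic acid
Conditions: 1 M HCl, Et2O, 0 °C
Reagents that add atoms: none
Why: Proton transfer from the mineral acid frees the carboxylic acid, and the amine stays in the aqueous phase as its hydrochloride. The quaternary centre has no α-hydrogen and cannot racemise.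

Step 6
Reactants: 8 (1R)-dienyl acid; 9 N-bromosuccinimide
Product: 10 (1S,4R,7S)-7-bromo-4-[(2E)-2,3-dibromobut-2-en-1-yl]-5,8,8-trimethyl-2-oxabicyclo[2.2.2]oct-5-en-3-one (bridged bromolactone with C3–O, C4–Br and C6 set)
Conditions: NBS (1.05 equiv), NaHCO3, MeCN, −20 → 0 °C, dark
Reagents that add atoms: N-bromosuccinimide 9, O=C1CCC(=O)N1Br
Why: This is a bromolactonization of a cyclohexadienecarboxylic acid, a known halolactonization class that gives bridged bicyclic lactones. Compound 9 transfers Br+ to C4, the diene terminus that leaves the positive charge spread over C3 and the methyl-bearing C1, and the carboxylate on C6 traps this bromonium or allyl cation at C3. The ring that closes is a six-membered δ-lactone (O–C7–C6–C1=C2–C3; 6-exo with respect to C3=C4 when counted through C1=C2), which completes a 2-oxabicyclo[2.2.2]oct-5-en-3-one; capture at C1 would require a four-membered lactone and is excluded. C3 is controlled by the tether: the carboxyl can reach C3 only on the ring face on which it sits at C6, so the oxygen ends cis to C7. C4 is controlled by the anti course of the addition: only the bromonium ion on the face away from the carboxylate can be opened intramolecularly, so bromine ends trans to the new C–O bond and cis to C11. The step needs site selectivity between the two diene termini and chemoselectivity against the arm. Attack of Br+ at C1, which would lead to a γ-lactone at C2, is disfavoured by the C1 methyl, the adjacent quaternary C6 and the less stabilised cation, and the dibromoalkene is too electron-poor to react. Low temperature, exclusion of light and the bicarbonate buffer should suppress radical allylic bromination and acid-promoted side reactions.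

Step 7
Reactants: 10 bromolactone
Product: 11 (1S,4R,6S)-6-bromo-4-[(2E)-2,3-dibromobut-2-en-1-yl]-4-(hydroxymethyl)-3,5,5-trimethylcyclohex-2-en-1-ol
Conditions: LiBH4, THF, MeOH (1 equiv), 0 → 40 °C; aqueous NH4Cl
Reagents that add atoms: none
Why: Hydride reduction of the lactone to the diol opens the temporary ring. LiBH4 leaves alkyl and vinyl bromides untouched, and the intermediate alkoxyborates are too weakly nucleophilic to displace the C4 bromide.

Step 8
Reactants: 11 diol
Product: 12 bis(triethylsilyl) ether of 11 (C3–OSiEt3 and C7–OSiEt3)
Conditions: TESOTf (2.5 equiv), 2,6-lutidine, CH2Cl2, −78 → 0 °C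
Reagents that add atoms: triethylsilyl trifluoromethanesulfonate, CC[Si](CC)(CC)OS(=O)(=O)C(F)(F)F
Why: Silylation of both hydroxyls with a silyl triflate and a hindered pyridine base. Masking the C3 oxygen blocks epoxide closure onto the trans C4 bromide in the basic steps that follow.

Step 9
Reactants: 12 bis(triethylsilyl) ether
Product: 13 (1R,4S,5S)-5-bromo-1-[(2E)-2,3-dibromobut-2-en-1-yl]-2,6,6-trimethyl-4-(triethylsilyloxy)cyclohex-2-ene-1-carbaldehyde
Conditions: (COCl)2, DMSO, CH2Cl2, −78 → −35 °C; Et3N, → 0 °C
Reagents that add atoms: none
Why: Swern oxidation applied directly to a primary triethylsilyl ether: the chlorosulfonium reagent cleaves the primary Si–O bond and the resulting alkoxysulfonium salt collapses to the aldehyde, while the secondary silyl ether at C3 should remain. The aldehyde has no α-hydrogen and cannot epimerise.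

Step 10
Reactants: 13 aldehyde
Product: 14 triethyl{[(1S,4R,6S)-6-bromo-4-[(2E)-2,3-dibromobut-2-en-1-yl]-4-ethenyl-3,5,5-trimethylcyclohex-2-en-1-yl]oxy}silane
Conditions: Ph3PCH3Br (3.0 equiv), KOtBu (2.7 equiv), THF, 0 → 40 °C
Reagents that add atoms: methyltriphenylphosphonium bromide, C[P+](c1ccccc1)(c1ccccc1)c1ccccc1.[Br-]
Why: Wittig methylenation; the unstabilised ylide reacts with hindered aldehydes, and the slight deficit of base spares the dibromoalkene. Loss of HBr across C3–C4 is blocked because the C3 hydrogen is cis to the bromine.

Step 11
Reactants: 14 vinyl compound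
Product: 16 {[(3S,4S,6S)-4,8-dibromo-1,5,5,9-tetramethylspiro[5.5]undeca-1,8-dien-3-yl]oxy}triethylsilane, via B-alkyl-9-BBN adduct 15 (not isolated)
Conditions: 9-BBN, THF, 0 → 25 °C; then Pd(dppf)Cl2 (10 mol %), AsPh3, Cs2CO3, DMF–THF–H2O, 25 → 50 °C, 0.01 M
Reagents that add atoms: none
Why: 9-BBN should add only to the monosubstituted C7=C8 alkene, with boron on C8. Zerovalent palladium then inserts into the C9–Br bond, which is flanked by a methyl group, in preference to the C10–Br bond next to the neopentyl-type C11, and intramolecular B-alkyl Suzuki–Miyaura coupling closes the six-membered ring B with retention of alkene geometry. The C10 bromine remains as the vinyl bromide of the target.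

Step 12
Reactants: 16 silyl ether
Product: 17 (3S,4S,6S)-4,8-dibromo-1,5,5,9-tetramethylspiro[5.5]undeca-1,8-dien-3-ol
Conditions: HF·pyridine, pyridine, THF, 0 → 25 °C
Reagents that add atoms: none
Why: Fluoride-mediated cleavage of the secondary triethylsilyl ether under buffered acidic conditions. No free alkoxide is formed next to the C4 bromide, so the bromohydrin should survive.

## Compound list

1 | 1-bromobut-2-yne | CC#CCBr | starting material
2 | (E)-1,2,3-tribromobut-2-ene | BrC/C(Br)=C(/C)Br | intermediate
3 | ethyl safranate (ethyl 2,6,6-trimethylcyclohexa-1,3-diene-1-carboxylate) | CCOC(=O)C1=C(C)C=CCC1(C)C | starting material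
4 | safranic acid (2,6,6-trimethylcyclohexa-1,3-diene-1-carboxylic acid) | OC(=O)C1=C(C)C=CCC1(C)C | intermediate
5 | dilithium trienediolate of 4 (dilithium (2,6,6-trimethylcyclohexa-2,4-dien-1-ylidene)methanediolate) | [Li+].[Li+].[O-]C([O-])=C1C(C)=CC=CC1(C)C | intermediate
6 | racemic 1-[(2E)-2,3-dibromobut-2-en-1-yl]-2,6,6-trimethylcyclohexa-2,4-diene-1-carboxylic acid | CC1=CC=CC(C)(C)C1(C/C(Br)=C(/C)Br)C(=O)O | intermediate
7 | 1-phenylethylammonium (1R)-1-[(2E)-2,3-dibromobut-2-en-1-yl]-2,6,6-trimethylcyclohexa-2,4-diene-1-carboxylate (single diastereomer; the structures do not show the hand of the amine) | CC1=CC=CC(C)(C)[C@]1(C/C(Br)=C(/C)Br)C(=O)[O-].CC([NH3+])c1ccccc1 | intermediate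
8 | (1R)-1-[(2E)-2,3-dibromobut-2-en-1-yl]-2,6,6-trimethylcyclohexa-2,4-diene-1-carboxylic acid | CC1=CC=CC(C)(C)[C@]1(C/C(Br)=C(/C)Br)C(=O)O | intermediate
9 | N-bromosuccinimide | O=C1CCC(=O)N1Br | starting material
10 | (1S,4R,7S)-7-bromo-4-[(2E)-2,3-dibromobut-2-en-1-yl]-5,8,8-trimethyl-2-oxabicyclo[2.2.2]oct-5-en-3-one | CC1=C[C@@H]2OC(=O)[C@@]1(C/C(Br)=C(/C)Br)C(C)(C)[C@@H]2Br | intermediate
11 | (1S,4R,6S)-6-bromo-4-[(2E)-2,3-dibromobut-2-en-1-yl]-4-(hydroxymethyl)-3,5,5-trimethylcyclohex-2-en-1-ol | CC1=C[C@H](O)[C@@H](Br)C(C)(C)[C@]1(C/C(Br)=C(/C)Br)CO | intermediate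
12 | triethyl{[(1S,4R,6S)-6-bromo-4-[(2E)-2,3-dibromobut-2-en-1-yl]-3,5,5-trimethyl-4-[(triethylsilyloxy)methyl]cyclohex-2-en-1-yl]oxy}silane | CC1=C[C@H](O[Si](CC)(CC)CC)[C@@H](Br)C(C)(C)[C@]1(C/C(Br)=C(/C)Br)CO[Si](CC)(CC)CC | intermediate
13 | (1R,4S,5S)-5-bromo-1-[(2E)-2,3-dibromobut-2-en-1-yl]-2,6,6-trimethyl-4-(triethylsilyloxy)cyclohex-2-ene-1-carbaldehyde | CC1=C[C@H](O[Si](CC)(CC)CC)[C@@H](Br)C(C)(C)[C@]1(C/C(Br)=C(/C)Br)C=O | intermediate
14 | triethyl{[(1S,4R,6S)-6-bromo-4-[(2E)-2,3-dibromobut-2-en-1-yl]-4-ethenyl-3,5,5-trimethylcyclohex-2-en-1-yl]oxy}silane | CC1=C[C@H](O[Si](CC)(CC)CC)[C@@H](Br)C(C)(C)[C@]1(C/C(Br)=C(/C)Br)C=C | intermediate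
15 | B-alkyl-9-BBN adduct of 14 (9-borabicyclo[3.3.1]nonan-9-yl group on C8) | CC1=C[C@H](O[Si](CC)(CC)CC)[C@@H](Br)C(C)(C)[C@]1(C/C(Br)=C(/C)Br)CCB1C2CCCC1CCC2 | intermediate
16 | {[(3S,4S,6S)-4,8-dibromo-1,5,5,9-tetramethylspiro[5.5]undeca-1,8-dien-3-yl]oxy}triethylsilane | CC1=C[C@H](O[Si](CC)(CC)CC)[C@@H](Br)C(C)(C)[C@]12CCC(C)=C(Br)C2 | intermediate
17 | (3S,4S,6S)-4,8-dibromo-1,5,5,9-tetramethylspiro[5.5]undeca-1,8-dien-3-ol | CC1=C[C@H](O)[C@@H](Br)C(C)(C)[C@]12CCC(C)=C(Br)C2 | target

## Step count and risk

Total step count: 12. Longest linear sequence: 11 steps (steps 2 to 12, from 3 to 17); step 1 is a one-step side branch.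

Least certain steps:

Step 6 (key step). The most likely failures are leakage of Br+ to the C1 terminus with closure of a γ-lactone at C2, loss of CO2 from the carboxylate next to the allyl cation (decarboxylative opening), and incomplete anti selectivity if the cation is captured after bromine has entered from the carboxylate face. Fallback: acid 8 is converted through its acid chloride ((COCl)2, catalytic DMF; then Me2NH) into (1R)-1-[(2E)-2,3-dibromobut-2-en-1-yl]-N,N,2,6,6-pentamethylcyclohexa-2,4-diene-1-carboxamide F1. This amide is treated with 9 in aqueous THF containing acetic acid. The amide oxygen is a better internal nucleophile and cannot be lost as CO2; it closes onto C3 to an iminium lactone that is hydrolysed in the same flask, and the route is rejoined at lactone 10.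

Step 3. Deprotonation may occur at the C1 methyl group, which lies next to the carboxylate, and give a cross-conjugated dianion and then the exocyclic methylene isomer; alkylation may also occur at C2 instead of the hindered C6. Fallback: ester 3 is reduced with DIBAL-H to (2,6,6-trimethylcyclohexa-1,3-dien-1-yl)methanol F2 and oxidised with MnO2 to safranal F3. Its potassium trienolate is formed reversibly with KOtBu in THF–tBuOH, so the linear, fully conjugated enolate is selected under thermodynamic control, and it is alkylated with 2 at the α-carbon to racemic 1-[(2E)-2,3-dibromobut-2-en-1-yl]-2,6,6-trimethylcyclohexa-2,4-diene-1-carbaldehyde F4. Pinnick oxidation (NaClO2, NaH2PO4, 2-methylbut-2-ene) then returns to acid 6.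

Step 11. Oxidative addition into the hindered, fully substituted C9–Br bond may be slow, so that protodeboronation and β-hydride elimination of the alkyl partner take over, or palladium may insert at C10–Br and close a five-membered ring. Fallback: the coupling and the ring closure are separated. Aldehyde 13 undergoes Stille coupling with tributyl(vinyl)stannane (Pd2(dba)3, AsPh3, CuI, DMF) at the less hindered C9–Br to give (1R,4S,5S)-5-bromo-1-[(2E)-2-bromo-3-methylpenta-2,4-dien-1-yl]-2,6,6-trimethyl-4-(triethylsilyloxy)cyclohex-2-ene-1-carbaldehyde F5. Wittig methylenation gives triethyl{[(1S,4R,6S)-6-bromo-4-[(2E)-2-bromo-3-methylpenta-2,4-dien-1-yl]-4-ethenyl-3,5,5-trimethylcyclohex-2-en-1-yl]oxy}silane F6. Ring-closing metathesis with the second-generation Grubbs catalyst forms C7=C8 and gives {[(3S,4S,6R)-4,10-dibromo-1,5,5,9-tetramethylspiro[5.5]undeca-1,7,9-trien-3-yl]oxy}triethylsilane F7. Diimide (2-nitrobenzenesulfonyl hydrazide, Et3N) reduces only the disubstituted C7=C8 bond and returns to 16.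

Step 9. Discrimination between the primary, neopentyl-type silyl ether and the secondary allylic one may be insufficient, leading to oxidation at C3 as well or to no reaction at C7. Fallback: lactone 10 is opened with Me2AlN(OMe)Me (from AlMe3 and MeNHOMe·HCl, CH2Cl2) to (1R,4S,5S)-5-bromo-1-[(2E)-2,3-dibromobut-2-en-1-yl]-4-hydroxy-N-methoxy-N,2,6,6-tetramethylcyclohex-2-ene-1-carboxamide F8. The free C3 hydroxyl is silylated with TESOTf and 2,6-lutidine to its triethylsilyl ether F9, and DIBAL-H reduction of the amide returns to aldehyde 13 without any need to tell two silyl ethers apart.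

Step 4. The diastereomeric salts may not separate cleanly on crystallisation. Fallback: racemic acid 6 is carried through the conditions of step 6, which gives 10 together with its enantiomer, (1R,4S,7R)-7-bromo-4-[(2E)-2,3-dibromobut-2-en-1-yl]-5,8,8-trimethyl-2-oxabicyclo[2.2.2]oct-5-en-3-one F10. The rigid, neutral lactones are separated by preparative chromatography on a chiral stationary phase, and the route continues from 10.

## Further compounds

F1 | step 6 | (1R)-1-[(2E)-2,3-dibromobut-2-en-1-yl]-N,N,2,6,6-pentamethylcyclohexa-2,4-diene-1-carboxamide | CC1=CC=CC(C)(C)[C@]1(C/C(Br)=C(/C)Br)C(=O)N(C)C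
F2 | step 3 | (2,6,6-trimethylcyclohexa-1,3-dien-1-yl)methanol | CC1=C(CO)C(C)(C)CC=C1
F3 | step 3 | safranal (2,6,6-trimethylcyclohexa-1,3-diene-1-carbaldehyde) | CC1=C(C=O)C(C)(C)CC=C1
F4 | step 3 | racemic 1-[(2E)-2,3-dibromobut-2-en-1-yl]-2,6,6-trimethylcyclohexa-2,4-diene-1-carbaldehyde | CC1=CC=CC(C)(C)C1(C/C(Br)=C(/C)Br)C=O
F5 | step 11 | (1R,4S,5S)-5-bromo-1-[(2E)-2-bromo-3-methylpenta-2,4-dien-1-yl]-2,6,6-trimethyl-4-(triethylsilyloxy)cyclohex-2-ene-1-carbaldehyde | CC1=C[C@H](O[Si](CC)(CC)CC)[C@@H](Br)C(C)(C)[C@]1(C/C(Br)=C(/C)C=C)C=O
F6 | step 11 | triethyl{[(1S,4R,6S)-6-bromo-4-[(2E)-2-bromo-3-methylpenta-2,4-dien-1-yl]-4-ethenyl-3,5,5-trimethylcyclohex-2-en-1-yl]oxy}silane | CC1=C[C@H](O[Si](CC)(CC)CC)[C@@H](Br)C(C)(C)[C@]1(C/C(Br)=C(/C)C=C)C=C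
F7 | step 11 | {[(3S,4S,6R)-4,10-dibromo-1,5,5,9-tetramethylspiro[5.5]undeca-1,7,9-trien-3-yl]oxy}triethylsilane | CC1=C[C@H](O[Si](CC)(CC)CC)[C@@H](Br)C(C)(C)[C@]12C=CC(C)=C(Br)C2
F8 | step 9 | (1R,4S,5S)-5-bromo-1-[(2E)-2,3-dibromobut-2-en-1-yl]-4-hydroxy-N-methoxy-N,2,6,6-tetramethylcyclohex-2-ene-1-carboxamide | CC1=C[C@H](O)[C@@H](Br)C(C)(C)[C@]1(C/C(Br)=C(/C)Br)C(=O)N(C)OC
F9 | step 9 | (1R,4S,5S)-5-bromo-1-[(2E)-2,3-dibromobut-2-en-1-yl]-N-methoxy-N,2,6,6-tetramethyl-4-(triethylsilyloxy)cyclohex-2-ene-1-carboxamide | CC1=C[C@H](O[Si](CC)(CC)CC)[C@@H](Br)C(C)(C)[C@]1(C/C(Br)=C(/C)Br)C(=O)N(C)OC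
F10 | step 4 | (1R,4S,7R)-7-bromo-4-[(2E)-2,3-dibromobut-2-en-1-yl]-5,8,8-trimethyl-2-oxabicyclo[2.2.2]oct-5-en-3-one (enantiomer of 10) | CC1=C[C@H]2OC(=O)[C@]1(C/C(Br)=C(/C)Br)C(C)(C)[C@H]2Br
A1 | alternative 1 | (6R)-8-bromo-1,5,5,9-tetramethylspiro[5.5]undeca-1,8-diene | CC1=CCCC(C)(C)[C@]12CCC(C)=C(Br)C2
A2 | alternative 2 | (6S)-10-methoxy-1,5,5,9-tetramethylspiro[5.5]undeca-1,7,9-trien-3-one | CC1=CC(=O)CC(C)(C)[C@]12C=CC(C)=C(OC)C2
A3 | alternative 3 | tert-butyldimethyl{[(5R,8R)-2,6,10,10-tetramethylspiro[4.5]deca-1,6-dien-8-yl]oxy}silane | CC1=C[C@@]2(CC1)C(C)=C[C@H](O[Si](C)(C)C(C)(C)C)CC2(C)C
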